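**Retrosynthetic overview**

1. Target ⇐ benzoylation of the C5 alcohol ⇐ catalyst-controlled reduction of the C5 aryl ketone of the seven-membered ring B (C5 = benzylic C–O carbon, C6 and C7 = the two CHMe carbons, C8 = CH2, C9 = spiro carbon).
2. Ring B ⇐ two-carbon ring expansion of an achiral spiro-1-indanone (C5 bonded directly to C8) with (E)-2-butene: rhodium cuts the C5–C8 bond and joins both ends to the alkene, making C8–C7 and C6–C5 and the C6/C7 stereocenters in one operation.
3. Enabling feature: C5 and C8 hang on the two ortho carbons of ring A (C8 through C9), so tying them gives a five-membered aryl ketone. C8 sits on the quaternary spiro carbon C9, so the alkylrhodium has no β-hydrogen, and the symmetric dienone ring C makes C9 non-stereogenic.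
4. Spiro-indanone ⇐ para-C-alkylation (dearomatisation) of a biaryl phenol by its own chloromethyl ketone ⇐ ester homologation ⇐ Suzuki–Miyaura coupling of two bought arenes.
5. Ring order: rings A and C bought as arenes → temporary five-membered ring closed while ring C is dearomatised → ring B by ring expansion, which consumes the five-membered ring.

Key step: step 4

Remark: the sense of induction of the chiral carbene ligand in step 4 cannot be predicted, so the ligand enantiomer that leads to the (6S,7R) ketone is to be fixed by a screen.

**Route**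

Step 1
Reactants: 1 methyl 2-bromo-3,4,5-trimethoxybenzoate; 2 2,6-dimethoxy-4-(4,4,5,5-tetramethyl-1,3,2-dioxaborolan-2-yl)phenol
Product: 3 methyl 2-(4-hydroxy-3,5-dimethoxyphenyl)-3,4,5-trimethoxybenzoate
Conditions: Pd(OAc)2 (3 mol%), SPhos (6 mol%), K3PO4 (3 equiv), toluene/H2O 10:1, 90 °C
Reagents that add atoms: none
Why: Suzuki–Miyaura cross-coupling, in which the electron-rich biaryl phosphine should allow oxidative addition into the doubly ortho-substituted aryl bromide and the free phenol is carried as its phenoxide; no stereocenter is formed.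

Step 2
Reactants: 3 methyl 2-(4-hydroxy-3,5-dimethoxyphenyl)-3,4,5-trimethoxybenzoate
Product: 5 2-chloro-1-[2-(4-hydroxy-3,5-dimethoxyphenyl)-3,4,5-trimethoxyphenyl]ethan-1-one, via dilithium hemiketal alkoxide 4 (not isolated)
Conditions: ICH2Cl (3 equiv), MeLi·LiBr (4 equiv, slow addition), THF, −78 °C; then AcOH, −78 °C to rt
Reagents that add atoms: chloroiodomethane, ClCI
Why: Homologation of an ester to a chloromethyl ketone with chloromethyllithium (a lithium carbenoid made in the flask by iodine–lithium exchange), where the first equivalent of MeLi masks the phenol as its lithium phenoxide and the tetrahedral adduct 4 is stable at −78 °C, so that only one CH2Cl unit should add before the acidic quench.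

Step 3
Reactants: 5 2-chloro-1-[2-(4-hydroxy-3,5-dimethoxyphenyl)-3,4,5-trimethoxyphenyl]ethan-1-one
Product: 6 3,5,5',6',7'-pentamethoxyspiro[cyclohexa-2,5-diene-1,1'-indene]-3',4(2'H)-dione (spiro-indanone)
Conditions: KOtBu (1.05 equiv), tBuOH/THF, 0.005 M, 25 to 50 °C
Reagents that add atoms: none
Why: Alkylative dearomatisation of a phenoxide (Ar1-5 participation, 5-exo-tet), in which the para carbon of ring C, held over the CH2Cl carbon by the twisted biaryl, should displace chloride and so close the five-membered ketone ring, create the spiro carbon and unveil the 2,6-dimethoxycyclohexadienone at once; O-alkylation is impossible within the molecule and is held back between molecules by high dilution, and the spiro carbon is not a stereocenter.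

Step 4
Reactants: 6 spiro-indanone; 7 (E)-but-2-ene
Product: 10 (6S,7R)-trans-6,7-dimethyl spiro-benzocycloheptenedione, via indanone N-pyridyl ketimine 8 (not isolated), via ring-expanded N-pyridyl ketimine 9 (not isolated)
Conditions: [Rh(C2H4)2Cl]2 (5 mol%), one enantiomer of 1,3-bis(2-isopropylphenyl)-4,5-diphenylimidazolidin-2-ylidene (12 mol%), 2-amino-3-picoline (1 equiv), TsOH·H2O (20 mol%), H2O (1 equiv), (E)-2-butene (10 equiv, condensed in), THF, 130 °C, sealed vessel
Reagents that add atoms: water, O (hydrolysis of ketimine 9 returns the carbonyl oxygen that the condensation to 8 released; no net uptake)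
Why: Proposed new method: 2-amino-3-picoline condenses with the aryl ketone to ketimine 8, whose pyridine nitrogen steers monovalent rhodium into the bond between the imidoyl carbon and the CH2 group of the five-membered ring to give a six-membered rhodacycle of trivalent rhodium; (E)-2-butene then inserts syn into one Rh–C bond, C–C reductive elimination with retention gives ketimine 9, and hydrolysis releases 10 and the aminopyridine. The closest known reaction type is the rhodium/NHC/aminopyridine-catalysed two-carbon ring expansion of 1-indanones with ethylene and their [5+2] annulation with internal alkynes; neither an internal alkene nor an enantioselective version has been shown, hence the label. The seven-membered ring B closes by reductive elimination from an eight-membered rhodacycle (formal [5+2], with the five-membered ring opened), not by a chain cyclisation. C6 and C7 arise together: syn insertion plus retentive reductive elimination place both new bonds on one face of the E-alkene, which fixes the trans relation (expected to be the thermodynamic one as well, since C6 can equilibrate through the enamine of 9), and the C2-symmetric chiral NHC on rhodium chooses between the two enantiotopic alkene faces and so sets the absolute configuration. The step needs cleavage at the aryl ketone and not at the ring C carbonyl, and reductive elimination faster than β-hydride elimination: the first is secured because the cross-conjugated ring C carbonyl has only sp2 neighbours and because the quaternary spiro carbon leaves the Rh–CH2 group without β-hydrogens, while the second rests on the chelated metallacycle and the strongly donating NHC and is the main risk.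

Step 5
Reactants: 10 (6S,7R)-trans-6,7-dimethyl spiro-benzocycloheptenedione
Product: 11 (5R,6S,7R)-5-hydroxy-1,2,3,3',5'-pentamethoxy-6,7-dimethyl-5,6,7,8-tetrahydrospiro[benzo[7]annulene-9,1'-cyclohexa[2,5]dien]-4'-one
Conditions: (S)-2-methyl-CBS-oxazaborolidine (0.5 equiv), BH3·SMe2 (0.6 equiv), THF, −20 °C; then MeOH, aq. NH4Cl
Reagents that add atoms: none
Why: Corey–Bakshi–Shibata reduction, in which the (S)-oxazaborolidine should deliver hydride to the face of the aryl ketone that gives the (5R) carbinol (aryl as the large group, as for 1-tetralone), that is trans to the C6 methyl group, under catalyst control, while the cross-conjugated ring C carbonyl is a poorer hydride acceptor and should survive limiting borane at low temperature.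

Step 6
Reactants: 11 (5R,6S,7R)-5-hydroxy-1,2,3,3',5'-pentamethoxy-6,7-dimethyl-5,6,7,8-tetrahydrospiro[benzo[7]annulene-9,1'-cyclohexa[2,5]dien]-4'-one
Product: 12 (5R,6S,7R)-1,2,3,3',5'-pentamethoxy-6,7-dimethyl-4'-oxo-5,6,7,8-tetrahydrospiro[benzo[7]annulene-9,1'-cyclohexa[2,5]dien]-5-yl benzoate (CNP0201356.1)
Conditions: BzCl (1.5 equiv), Et3N (2 equiv), DMAP (10 mol%), CH2Cl2, 0 °C to rt
Reagents that add atoms: benzoyl chloride, O=C(Cl)c1ccccc1
Why: Acylation of the secondary benzylic alcohol under nucleophilic catalysis by DMAP, which does not touch the C5–O bond, so that C5 keeps its configuration.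

**Compound list**

1 | methyl 2-bromo-3,4,5-trimethoxybenzoate | COC(=O)c1cc(OC)c(OC)c(OC)c1Br | starting material
2 | 2,6-dimethoxy-4-(4,4,5,5-tetramethyl-1,3,2-dioxaborolan-2-yl)phenol | COc1cc(B2OC(C)(C)C(C)(C)O2)cc(OC)c1O | starting material
3 | methyl 2-(4-hydroxy-3,5-dimethoxyphenyl)-3,4,5-trimethoxybenzoate | COC(=O)c1cc(OC)c(OC)c(OC)c1-c1cc(OC)c(O)c(OC)c1 | intermediate
4 | dilithium salt of the chloromethyl methyl hemiketal of 5 (phenoxide and hemiketal alkoxide; formed in the flask) | COc1cc(cc(OC)c1[O-])-c1c(OC)c(OC)c(OC)cc1C([O-])(OC)CCl.[Li+].[Li+] | intermediate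
5 | 2-chloro-1-[2-(4-hydroxy-3,5-dimethoxyphenyl)-3,4,5-trimethoxyphenyl]ethan-1-one | COc1cc(cc(OC)c1O)-c1c(OC)c(OC)c(OC)cc1C(=O)CCl | intermediate
6 | 3,5,5',6',7'-pentamethoxyspiro[cyclohexa-2,5-diene-1,1'-indene]-3',4(2'H)-dione (achiral spiro-indanone) | COC1=CC2(C=C(OC)C1=O)CC(=O)c1cc(OC)c(OC)c(OC)c12 | intermediate
7 | (E)-but-2-ene | C/C=C/C | starting material
8 | N-(3-methylpyridin-2-yl) ketimine of 6 at the aryl ketone (formed in the flask) | COC1=CC2(C=C(OC)C1=O)CC(=Nc1ncccc1C)c1cc(OC)c(OC)c(OC)c12 | intermediate
9 | N-(3-methylpyridin-2-yl) ketimine of 10 at C5 (formed in the flask) | COC1=CC2(C=C(OC)C1=O)C[C@@H](C)[C@H](C)C(=Nc1ncccc1C)c1cc(OC)c(OC)c(OC)c12 | intermediate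
10 | (6S,7R)-1,2,3,3',5'-pentamethoxy-6,7-dimethyl-7,8-dihydrospiro[benzo[7]annulene-9,1'-cyclohexa[2,5]diene]-4',5(6H)-dione | COC1=CC2(C=C(OC)C1=O)C[C@@H](C)[C@H](C)C(=O)c1cc(OC)c(OC)c(OC)c12 | intermediate
11 | (5R,6S,7R)-5-hydroxy-1,2,3,3',5'-pentamethoxy-6,7-dimethyl-5,6,7,8-tetrahydrospiro[benzo[7]annulene-9,1'-cyclohexa[2,5]dien]-4'-one | COC1=CC2(C=C(OC)C1=O)C[C@@H](C)[C@H](C)[C@@H](O)c1cc(OC)c(OC)c(OC)c12 | intermediate
12 | (5R,6S,7R)-1,2,3,3',5'-pentamethoxy-6,7-dimethyl-4'-oxo-5,6,7,8-tetrahydrospiro[benzo[7]annulene-9,1'-cyclohexa[2,5]dien]-5-yl benzoate | COC1=CC2(C=C(OC)C1=O)C[C@@H](C)[C@H](C)[C@@H](OC(=O)c1ccccc1)c1cc(OC)c(OC)c(OC)c12 | target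

**Step count and risks**

Total step count: 6. Longest linear sequence: 6 steps (1 to 12; 2 enters in step 1 and 7 in step 4).

Steps most likely to fail:

1. Step 4 (proposed new method). The internal alkene may insert too slowly, or the secondary alkylrhodium may undergo β-hydride elimination before C–C reductive elimination and give ring-opened products. The two alkene faces may be poorly differentiated, or ring C may suffer acid-promoted dienone–phenol rearrangement or enamine addition at 130 °C. The fallback uses known chemistry, sets out from 6 and comes back at 10. Ring expansion of 6 with ethylene under the established conditions ([Rh(C2H4)2Cl]2, IMes, 2-amino-3-picoline, TsOH·H2O, ethylene 7 bar, THF, 130 °C) should give the unsubstituted spiro-benzocycloheptenedione F1. Dehydrogenation with IBX (DMSO/toluene, 70 °C) should give the 6,7-enone F2. Copper-catalysed asymmetric conjugate addition of Me2Zn (Cu(OTf)2, chiral phosphoramidite, toluene, −30 °C) would set C7 and give the (7R)-7-methyl ketone F3; the ring C dienone is expected to be slower because its β-carbons are neopentylic and carry α-methoxy groups. Kinetic enolisation (LiHMDS, THF, −78 °C) and MeI should then methylate C6 trans to the C7 methyl group and return to 10.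

2. Step 5. Hydride transfer to the ring C dienone carbonyl may compete with reduction of the aryl ketone, or a mismatched catalyst/substrate pairing may erode facial selectivity. The fallback sets out from 10 and comes back at 11. Both carbonyls are reduced on purpose with (S)-2-methyl-CBS-oxazaborolidine and excess BH3·SMe2 (THF, −20 °C), C5 still being set by the catalyst, to give the diol F4 as a mixture of ring C carbinol epimers. The bis-allylic ring C carbinol is then re-oxidised selectively with activated MnO2 (CH2Cl2, rt), which should leave the hindered benzylic C5 alcohol and return to 11.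

3. Step 3. Intermolecular O-alkylation and oligomerisation may outrun the para-C-alkylation, or the chloromethyl ketone may degrade under base. The fallback sets out from 1 and comes back at 6, forming the other bond to the spiro carbon. Crossed Claisen condensation of 1 with the trianion of (4-hydroxy-3,5-dimethoxyphenyl)acetic acid (LiHMDS, THF, −78 to 0 °C) should give the β-keto acid F5, which loses CO2 on acidic work-up to the bromo deoxybenzoin F6. Zerovalent palladium (from Pd(OAc)2 and a bulky biaryl dialkylphosphine, K2CO3, dioxane, 110 °C) should then insert into the C–Br bond and arylate the para carbon of the phenoxide (arylative dearomatisation), closing the five-membered ring and returning to 6.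

Further compounds

F1 | step 4 | 1,2,3,3',5'-pentamethoxy-7,8-dihydrospiro[benzo[7]annulene-9,1'-cyclohexa[2,5]diene]-4',5(6H)-dione | COC1=CC2(C=C(OC)C1=O)CCCC(=O)c1cc(OC)c(OC)c(OC)c12
F2 | step 4 | 1,2,3,3',5'-pentamethoxyspiro[benzo[7]annulene-9,1'-cyclohexa[2,5]diene]-4',5(8H)-dione (6,7-enone) | COC1=CC2(C=C(OC)C1=O)CC=CC(=O)c1cc(OC)c(OC)c(OC)c12
F3 | step 4 | (7R)-1,2,3,3',5'-pentamethoxy-7-methyl-7,8-dihydrospiro[benzo[7]annulene-9,1'-cyclohexa[2,5]diene]-4',5(6H)-dione | COC1=CC2(C=C(OC)C1=O)C[C@@H](C)CC(=O)c1cc(OC)c(OC)c(OC)c12
F4 | step 5 | (5R,6S,7R)-1,2,3,3',5'-pentamethoxy-6,7-dimethyl-5,6,7,8-tetrahydrospiro[benzo[7]annulene-9,1'-cyclohexa[2,5]diene]-4',5-diol (mixture of epimers at C4') | COC1=CC2(C=C(OC)C1O)C[C@@H](C)[C@H](C)[C@@H](O)c1cc(OC)c(OC)c(OC)c12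
F5 | step 3 | 3-(2-bromo-3,4,5-trimethoxyphenyl)-2-(4-hydroxy-3,5-dimethoxyphenyl)-3-oxopropanoic acid | COc1cc(cc(OC)c1O)C(C(=O)O)C(=O)c1cc(OC)c(OC)c(OC)c1Br
F6 | step 3 | 1-(2-bromo-3,4,5-trimethoxyphenyl)-2-(4-hydroxy-3,5-dimethoxyphenyl)ethan-1-one | COc1cc(CC(=O)c2cc(OC)c(OC)c(OC)c2Br)cc(OC)c1O
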